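The numbers in the tables were generated by integration on assumed constants; scatter was added.

The time allowed is the same in each new flask, 80 min, but a feed takes part of it away.

| setting | theta | epsilon | gamma | red | green | violet | teal |
|---|---|---|---|---|---|---|---|
| starting material | 0.085 M | 0.043 M | 0.064 M | 0.085 M (fed, over 30 min) | 0.085 M | 0.085 M | 0.085 M (fed, over 8.0 min) |
| partner | 0.085 M | 0.085 M | 0.085 M | 0.0850 M | 0.0850 M | 0.0850 M (fed, over 30 min) | 0.0850 M |
| base | 4.25 mM | 4.25 mM | 4.25 mM | 4.25 mM | 4.25 mM | 4.25 mM | 4.25 mM |
| scavenger | 0.085 M | 0.085 M | 0.085 M | 0.0850 M | 0.0850 M | 0.0850 M | 0.0850 M |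
| remark | run made earlier | run made earlier | run made earlier | all else is in the flask from the start; the feed brings no volume worth counting | everything together at the start | all else is in the flask from the start; the feed brings no volume worth counting | all else is in the flask from the start; the feed brings no volume worth counting |
| time |  |  |  | 80 min | 80 min | 80 min | 80 min |

- a species is counted by the starting material in it: one side product counts as two

- which flask leads in amount of side product, in percent of the starting material charged ("all alike" within 1.5 percentage points) (red / green / violet / teal / all alike)
- how much side product is there at the end, in percent of the starting material charged: red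
- how much side product is there at the end, in percent of the starting material charged: green
- how much side product is there at the end, in percent of the starting material charged: violet
- how much side product is there at the end, in percent of the starting material charged: teal

Green has the charges of theta, so theta's curve stands for green.

| run | time / min | side product / % | target / % | starting material / % |
|---|---|---|---|---|
| theta | 5.00 | 0 | 3 | 97 |
| theta | 15.0 | 7 | 2 | 91 |
| theta | 30.0 | 22 | 6 | 65 |
| theta | 40.0 | 37 | 9 | 49 |
| theta | 60.0 | 64 | 9 | 31 |
| theta | 80.0 | 70 | 6 | 22 |
| epsilon | 6.00 | 0 | 3 | 99 |
| epsilon | 10.0 | 0 | 2 | 96 |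
| epsilon | 20.0 | 7 | 5 | 90 |
| epsilon | 30.0 | 11 | 4 | 81 |
| epsilon | 50.0 | 29 | 9 | 66 |
| epsilon | 80.0 | 49 | 10 | 45 |
| gamma | 12.0 | 5 | 2 | 95 |
| gamma | 25.0 | 14 | 4 | 83 |
| gamma | 40.0 | 27 | 8 | 61 |
| gamma | 50.0 | 37 | 8 | 52 |
| gamma | 60.0 | 48 | 10 | 42 |
| gamma | 80.0 | 64 | 11 | 29 |

(scatter of a reading: 1.5 percentage points)

Theta shows 7% side product at 15.0 min and 64% at 60.0 min: a lag (induction period), then a rise that flattens to 6 percentage points over the last 20.0 min. So theta's last reading, 70%, is the estimate for green.

A steady feed over 30 min enters on average at its midpoint, 15.0 min late. This mean entry delay replaces the feed by a whole charge added that much later, whichever species is fed. A fed flask then ends where theta stood one delay earlier. The last rise of theta therefore costs red and violet 4.5 points each, which gives them 65.5%. Teal, delayed 4.00 min, stands 1.2 points behind green, at 68.8%, the margin being 1.5 points. This reckoning puts green first, but with teal inside the margin.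

But epsilon, charged with 0.043 M of starting material, reached 49% at 80.0 min, less than theta, so red, short of its charge during its feed, may end below the reckoned figure. Theta and epsilon hold the same partner charge, 0.085 M, and gamma too, so for violet the delay stays the estimate.

The forecast gives green 71%, teal 68%, red 60% and violet 61%, with green leading, and says: “A feed delays things by about half its length.” It stands 5.5 points below this reckoning for red.

The flasks give 71.5% in green, 69.8% in teal, 63.9% in red and 63.9% in violet, so green leads.

    starting material + partner + released group → target + 2 released group (k = 1.10 M⁻² s⁻¹)
    starting material + partner → target + released group (k = 7.80 × 10⁻⁴ M⁻¹ s⁻¹)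
    base + released group ⇌ salt, settled at all times (K = 1.20 × 10⁶ M⁻¹)
    released group → by-product carried off (k = 0.00160 s⁻¹)
    starting material + target → side product (k = 0.0280 M⁻¹ s⁻¹)
    starting material + released group ⇌ idle adduct, settled at all times (K = 14.0 M⁻¹)
    scavenger + released group → scavenged by-product (k = 0.0310 M⁻¹ s⁻¹)

In green at 80.0 min, starting material goes 6.0 times as fast into side product as into target by the step with released group. At that time green holds 6.09% target, which is made at 0.434 of the rate of its loss, each step taken net. Green stands 7.6 points above red, against 4.5 points reckoned, and 1.7 points above teal, against 1.2 points reckoned. Violet fed over 9.00 min has a mean entry delay of 4.50 min, which takes green's figure down to 70.1%; that flask gives 69.6%.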